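- The enzyme was what I watched in Friday's flask, which is the flask asked about. I wanted one number from it: how much target one charge makes in its working life.

- Friday's: substrate 12 mM; enzyme 0.023 mol%; the very flask that is asked about, followed so far
- flask: substrate 12 mM; enzyme 0.023 mol%; time 3.0 d

Friday's run (percent of the substrate charged)

| time / d | target / % | substrate / % |
|---|---|---|
| 0.625 | 29.4 | 70.3 |
| 1.25 | 41.6 | 58.3 |
| 1.67 | 45.1 | 54.6 |
| 2.50 | 49.9 | 50.7 |

(each reading ± 0.3 percentage points)

- autumn: at 3.0 d take out 90% of the target then present, then wait 6.0 d
- summer: at 3.0 d add substrate, 50.0% of the amount charged, then wait 6.0 d
- midnight: change nothing and wait 6.0 d more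
- dawn: at 3.0 d add enzyme, 100% of the amount charged, then wait 6.0 d

- removed target is counted in
- the earlier runs were read with a standard deviation of 0.3 percentage points
- on the list of suspects stand: substrate + enzyme -> target + enzyme; substrate + enzyme -> spent catalyst
- additions bring no volume worth counting

1. target, in percent of the substrate first charged, at 3.0 d
2. which option adds most target ("none" when 2 percentage points or less is all one gets) (autumn / summer / midnight / dawn / none)
3. target present, with what was taken out counted in, in percent of the substrate first charged, after summer
4. target present, with what was taken out counted in, in percent of the substrate first charged, after midnight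

- I took the enzyme to fade at a steady fractional rate, so that equal ratios of new target follow in equal stretches of time. From 0.625 d to 1.25 d the new target was a fraction 0.415 of the first reading, and that gave a first ceiling of 50.3%.
- Put back, this first answer predicted 48.8% at 2.50 d, but the reading was 49.9%, a gap of 1.1 percentage points against a scatter of 0.3 points. So I went round again on the later stretch, where the fraction was 0.200.
- That gave 52.0%. This reading, with the scatter of the readings in it, I took as the ceiling, the target in percent of the substrate charged that one charge of enzyme makes in its working life, or its total turnover number in other units. The fading rate read there was 1.29 d⁻¹.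
- Fastest rung: the half-life I read for the enzyme was 0.538 d, shorter than the 1.49 d the opening rate I read needs to use the charged substrate. So I expected the enzyme to fade while much substrate stood.
- Next rung: 3.0 d is 5.58 half-lives. I reckoned 2.09% of the enzyme still working, target at 50.9% and substrate at 49.1%.
- Slowest rung: the wait of 6.0 d. Midnight, autumn and summer leave the enzyme as it stands, so I gave each the spare 1.1 points, against a margin of 2 points. To dawn I gave a second ceiling of the same size, larger than the substrate I reckoned left, so I reckoned its gain at that substrate, more than the spare.
- The forecast, higher than my reckoning at 51.5%, chose dawn and gave 55% after summer and 54.9% after midnight, holding that the enzyme “makes a fixed amount of target before it is spent”.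
- The flask gave 50.8%, and dawn added the most, 49 points, with 51.8% after summer and 52.8% after midnight. The share of enzyme still able to turn over at 3.0 d was 2.50%, beside my 2.09%. Against that result the ceiling leaves 1.2 points, and midnight added 1.9 points.

    substrate + enzyme → target + enzyme, rate k1*[substrate]^1.5*[enzyme]/(1 + ([substrate]/Kh1)^1.5) (1.30 mM, k = 3.20 × 10⁶ L¹·⁵ mol⁻¹·⁵ h⁻¹)
    substrate + enzyme → spent catalyst (k = 7.00 L mol⁻¹ h⁻¹)

- For the flask with 0.0057 mol% of enzyme, the ceiling scaled by the loading gave 12.9%. The computed target at 3.0 d was 10.3%, less than that, with 0.395% of its enzyme left and 89.7% of its substrate.

(The readings come from a simulation from invented constants; scatter was added.)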